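**Plan**

- Retrosynthesis: cut the phenol O–Si bond (last step), then the acyl C–O bond of the ester, giving (R)-terpinen-4-ol 11 and silyl-protected 4-hydroxy-3,5-diprenylbenzoic acid 16. In 11 cut the ring bonds C3–C4 and C1–C6 together (ring numbering: C1 = methyl-bearing alkene carbon, C2 = alkene CH, C3 = CH2, C4 = carbinol carbon, C5 and C6 = CH2). In 16 cut the two aryl–CH2 bonds.
- Enabling feature: the carbinol carbon C4 (O, isopropyl) is homoallylic to the ring alkene through C3 (C4–C3H2–C2H=C1), which is the retron of a carbonyl allylboration. C1 is a fully substituted alkene carbon that can have carried boron and received C6 by a 1,2-shift. The ring therefore splits into a C3–C2–C1(CH3) unit (but-3-en-2-ol) and a C6–C5–C4(=O)–isopropyl unit (a β-boryl ketone).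
- Forward: carbamate 2 and masked β-boryl ketone 5 are made in one and two steps. One pot then joins them (C6–C1, lithiation–borylation and 1,2-metallate shift) and closes the six-membered ring (C3–C4, intramolecular allylboration). Carbamate, boron, the B–O bridge and the ketal are all helpers that leave in the same pot. The arene is built by silylation, twofold prenyl Stille coupling and Pinnick oxidation; esterification and desilylation finish.
- Stereochemistry: the only stereocentre (C4, R) comes from commercial (R)-but-3-en-2-ol. Its C–O centre becomes a C–B centre, which is relayed 1,4 across the forming ring to C4 and is itself erased.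

Key step: step 4

Assumption: 1, 3, 12 and 14 are taken as purchasable, and borylation of the lithiated secondary allylic carbamate is taken to proceed with retention and the 1,2-shift with inversion, the established course with pinacol boronic esters.

**Route**

Step 1
Reactants: 1 (R)-but-3-en-2-ol
Product: 2 (R)-but-3-en-2-yl N,N-diisopropylcarbamate
Conditions: iPr2NCOCl, Et3N, CH2Cl2, reflux
Reagents that add atoms: N,N-diisopropylcarbamoyl chloride, CC(C)N(C(C)C)C(=O)Cl
Why: O-carbamoylation (acyl substitution at the carbamoyl chloride) does not touch the C–O stereocentre and installs the group that later directs α-lithiation and serves as the leaving group.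

Step 2
Reactants: 3 4-methylpent-1-en-3-one
Product: 4 4-methyl-1-(4,4,5,5-tetramethyl-1,3,2-dioxaborolan-2-yl)pentan-3-one
Conditions: B2pin2, CuCl (cat.), DPEphos (cat.), NaOtBu (cat.), MeOH, THF, rt
Reagents that add atoms: bis(pinacolato)diboron, CC1(C)OB(OC1(C)C)B1OC(C)(C)C(C)(C)O1
Why: copper-catalysed conjugate borylation of an enone (a boryl complex of monovalent copper adds 1,4 and methanol protonates the copper enolate) should place boron on the unsubstituted β-carbon.

Step 3
Reactants: 4 4-methyl-1-(4,4,5,5-tetramethyl-1,3,2-dioxaborolan-2-yl)pentan-3-one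
Product: 5 2-(3,3-dimethoxy-4-methylpentyl)-4,4,5,5-tetramethyl-1,3,2-dioxaborolane
Conditions: HC(OMe)3, MeOH, p-TsOH·H2O (cat.), rt; Et3N quench
Reagents that add atoms: trimethyl orthoformate, COC(OC)OC; methanol, CO
Why: acid-catalysed ketalisation driven by the orthoformate masks the ketone against the organolithium of step 4 as a dimethyl ketal that very mild aqueous acid removes, while the pinacol boronate is retained.

Step 4
Reactants: 2 (R)-but-3-en-2-yl N,N-diisopropylcarbamate; 5 2-(3,3-dimethoxy-4-methylpentyl)-4,4,5,5-tetramethyl-1,3,2-dioxaborolane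
Product: 11 (R)-terpinen-4-ol [(1R)-4-methyl-1-(propan-2-yl)cyclohex-3-en-1-ol], via lithiated carbamate 6 (not isolated), via boronate complex 7 (not isolated), via allylboronate ketal 8 (not isolated), via keto allylboronate 9 (not isolated), via terpinenyl borate 10 (not isolated)
Conditions: sBuLi, TMEDA, Et2O, −78 °C; then 5, −78 °C to reflux; then 0.5 M aq. HCl, THF, 0 to 40 °C (high dilution)
Reagents that add atoms: water, O
Why: Proposed new method: sBuLi removes the α-oxy allylic proton of 2 with retention, the configurationally stable lithio carbamate 6 is borylated at the α-carbon with retention by 5, and the 1,2-metallate shift of complex 7 (alkyl group anti to the departing carbamate, inversion at carbon) forms the C6–C1 bond and gives the (R)-configured tertiary allylboronate 8; mild acid then unmasks ketone 9, whose allylboron unit adds through its terminal CH2 to the carbonyl carbon in a closed, B–O-bridged six-membered transition state, forming the C3–C4 bond and moving the double bond into the ring as C2H=C1(CH3). The closest known chemistry is the lithiation–borylation of secondary allylic carbamates to tertiary allylboronates and the stereospecific allylboration of carbonyl compounds by α,α-disubstituted allyl pinacol boronates; new is the intramolecular version onto a ketone with the tether on the boron-bearing carbon (type 3 in the classification of intramolecular ene reactions). The carbocycle closes in a 6-exo-trig mode at the carbonyl (endo with respect to the allyl unit) through a twisted bicyclo[2.2.2]octane-like transition state whose three bridges are the allyl unit, the CH2CH2 tether and B–O; the long partial C···C and B···O bonds should allow the twist that orbital overlap requires. The new stereocentre C4 is controlled by the boron-bearing carbon alone: the B–O bridge forces the carbonyl oxygen onto the boron face with isopropyl outside, so (R)-9 must give (R)-10 while the donor centre becomes sp2 (1,4-chirality transfer), and the ring alkene is necessarily cis. The step needs α- over γ-borylation (the known preference of these lithiated carbamates for pinacol boronic esters) and intramolecular allylboration over protodeboronation or intermolecular reaction (proximity of the ketone, dilution, and the low intermolecular reactivity of a tertiary pinacol allylboronate towards a branched ketone); the borate 10 is hydrolysed in the same aqueous medium.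

Step 5
Reactants: 12 4-hydroxy-3,5-diiodobenzaldehyde
Product: 13 4-[(tert-butyldimethylsilyl)oxy]-3,5-diiodobenzaldehyde
Conditions: TBSCl, imidazole, DMAP (cat.), DMF, rt
Reagents that add atoms: tert-butyldimethylsilyl chloride, CC(C)(C)[Si](C)(C)Cl
Why: silylation of the acidic phenol gives a protecting group that tolerates neutral cross-coupling, buffered oxidation and a lithium alkoxide, and that fluoride removes at the end without acid.

Step 6
Reactants: 13 4-[(tert-butyldimethylsilyl)oxy]-3,5-diiodobenzaldehyde; 14 tributyl(3-methylbut-2-en-1-yl)stannane (2.5 equiv)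
Product: 15 4-[(tert-butyldimethylsilyl)oxy]-3,5-bis(3-methylbut-2-en-1-yl)benzaldehyde
Conditions: Pd(PPh3)4 (cat.), DMF (degassed), 90 °C; aq. KF work-up
Reagents that add atoms: none
Why: twofold Stille coupling at the two activated C–I bonds should give the linear prenyl groups, because the allyl–palladium intermediate equilibrates and reductive elimination takes place at the unsubstituted allyl terminus, and the neutral conditions spare aldehyde and silyl ether.

Step 7
Reactants: 15 4-[(tert-butyldimethylsilyl)oxy]-3,5-bis(3-methylbut-2-en-1-yl)benzaldehyde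
Product: 16 4-[(tert-butyldimethylsilyl)oxy]-3,5-bis(3-methylbut-2-en-1-yl)benzoic acid
Conditions: NaClO2, NaH2PO4, 2-methylbut-2-ene (large excess), t-BuOH–THF–H2O, 0 °C to rt
Reagents that add atoms: sodium chlorite, [Na+].[O-]Cl=O
Why: Pinnick oxidation converts the aldehyde into the acid at buffered pH, and the large excess of 2-methylbut-2-ene intercepts the hypochlorous acid before it can reach the prenyl double bonds, which are of the same alkene class.

Step 8
Reactants: 16 4-[(tert-butyldimethylsilyl)oxy]-3,5-bis(3-methylbut-2-en-1-yl)benzoic acid; 11 (R)-terpinen-4-ol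
Product: 19 (1R)-4-methyl-1-(propan-2-yl)cyclohex-3-en-1-yl 4-[(tert-butyldimethylsilyl)oxy]-3,5-bis(3-methylbut-2-en-1-yl)benzoate, via acid chloride 17 (not isolated), via lithium alkoxide 18 (not isolated)
Conditions: 16, 1-chloro-N,N,2-trimethylprop-1-en-1-amine, CH2Cl2, 0 °C to rt; separately 11, nBuLi, THF, −78 to 0 °C; then solution of 17 added, −78 °C to rt
Reagents that add atoms: none
Why: acylation of a preformed lithium tertiary alkoxide by an aroyl chloride (made under neutral conditions with the α-chloroenamine, so no HCl meets the prenyl groups) is the standard route to hindered tertiary benzoates and leaves the C4–O bond, and hence the stereocentre, untouched.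

Step 9
Reactants: 19 (1R)-4-methyl-1-(propan-2-yl)cyclohex-3-en-1-yl 4-[(tert-butyldimethylsilyl)oxy]-3,5-bis(3-methylbut-2-en-1-yl)benzoate
Product: 20 (1R)-4-methyl-1-(propan-2-yl)cyclohex-3-en-1-yl 4-hydroxy-3,5-bis(3-methylbut-2-en-1-yl)benzoate
Conditions: TBAF, AcOH, THF, 0 °C
Reagents that add atoms: none
Why: fluoride-driven cleavage of the aryl silyl ether, buffered with acetic acid, should free the phenol without acid that could cyclise the ortho-prenyl phenol or ionise the tertiary ester.

**Compound list**

1 | (R)-but-3-en-2-ol | C[C@@H](O)C=C | starting material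
2 | (R)-but-3-en-2-yl N,N-diisopropylcarbamate | C[C@@H](OC(=O)N(C(C)C)C(C)C)C=C | intermediate
3 | 4-methylpent-1-en-3-one (isopropyl vinyl ketone) | CC(C)C(=O)C=C | starting material
4 | 4-methyl-1-(4,4,5,5-tetramethyl-1,3,2-dioxaborolan-2-yl)pentan-3-one | CC(C)C(=O)CCB1OC(C)(C)C(C)(C)O1 | intermediate
5 | 2-(3,3-dimethoxy-4-methylpentyl)-4,4,5,5-tetramethyl-1,3,2-dioxaborolane | COC(CCB1OC(C)(C)C(C)(C)O1)(OC)C(C)C | intermediate
6 | (R)-2-lithiobut-3-en-2-yl N,N-diisopropylcarbamate (lithium in place of the carbinol hydrogen, retention) | C[C@@]([Li])(OC(=O)N(C(C)C)C(C)C)C=C | intermediate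
7 | lithium (R)-[2-(N,N-diisopropylcarbamoyloxy)but-3-en-2-yl](3,3-dimethoxy-4-methylpentyl)(pinacolato)borate | C[C@@]([B-]1(CCC(OC)(OC)C(C)C)OC(C)(C)C(C)(C)O1)(OC(=O)N(C(C)C)C(C)C)C=C.[Li+] | intermediate
8 | (R)-2-(6,6-dimethoxy-3,7-dimethyloct-1-en-3-yl)-4,4,5,5-tetramethyl-1,3,2-dioxaborolane | C[C@@](CCC(OC)(OC)C(C)C)(B1OC(C)(C)C(C)(C)O1)C=C | intermediate
9 | (R)-2,6-dimethyl-6-(4,4,5,5-tetramethyl-1,3,2-dioxaborolan-2-yl)oct-7-en-3-one | C[C@@](CCC(=O)C(C)C)(B1OC(C)(C)C(C)(C)O1)C=C | intermediate
10 | 4,4,5,5-tetramethyl-2-{[(1R)-4-methyl-1-(propan-2-yl)cyclohex-3-en-1-yl]oxy}-1,3,2-dioxaborolane | CC1(C)OB(O[C@@]2(C(C)C)CC=C(C)CC2)OC1(C)C | intermediate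
11 | (R)-terpinen-4-ol, (1R)-4-methyl-1-(propan-2-yl)cyclohex-3-en-1-ol | O[C@@]1(C(C)C)CC=C(C)CC1 | intermediate
12 | 4-hydroxy-3,5-diiodobenzaldehyde | O=Cc1cc(I)c(O)c(I)c1 | starting material
13 | 4-[(tert-butyldimethylsilyl)oxy]-3,5-diiodobenzaldehyde | O=Cc1cc(I)c(O[Si](C)(C)C(C)(C)C)c(I)c1 | intermediate
14 | tributyl(3-methylbut-2-en-1-yl)stannane | CC(C)=CC[Sn](CCCC)(CCCC)CCCC | starting material
15 | 4-[(tert-butyldimethylsilyl)oxy]-3,5-bis(3-methylbut-2-en-1-yl)benzaldehyde | O=Cc1cc(CC=C(C)C)c(O[Si](C)(C)C(C)(C)C)c(CC=C(C)C)c1 | intermediate
16 | 4-[(tert-butyldimethylsilyl)oxy]-3,5-bis(3-methylbut-2-en-1-yl)benzoic acid | O=C(O)c1cc(CC=C(C)C)c(O[Si](C)(C)C(C)(C)C)c(CC=C(C)C)c1 | intermediate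
17 | 4-[(tert-butyldimethylsilyl)oxy]-3,5-bis(3-methylbut-2-en-1-yl)benzoyl chloride | O=C(Cl)c1cc(CC=C(C)C)c(O[Si](C)(C)C(C)(C)C)c(CC=C(C)C)c1 | intermediate
18 | lithium (1R)-4-methyl-1-(propan-2-yl)cyclohex-3-en-1-olate | [Li+].[O-][C@@]1(C(C)C)CC=C(C)CC1 | intermediate
19 | (1R)-4-methyl-1-(propan-2-yl)cyclohex-3-en-1-yl 4-[(tert-butyldimethylsilyl)oxy]-3,5-bis(3-methylbut-2-en-1-yl)benzoate | CC(C)=CCc1cc(C(=O)O[C@@]2(C(C)C)CC=C(C)CC2)cc(CC=C(C)C)c1O[Si](C)(C)C(C)(C)C | intermediate
20 | (1R)-4-methyl-1-(propan-2-yl)cyclohex-3-en-1-yl 4-hydroxy-3,5-bis(3-methylbut-2-en-1-yl)benzoate | CC(C)=CCc1cc(C(=O)O[C@@]2(C(C)C)CC=C(C)CC2)cc(CC=C(C)C)c1O | target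

**Count and risks**

Total step count: 9. Longest linear sequence: 5 steps (steps 2, 3, 4, 8, 9; equally steps 5, 6, 7, 8, 9).

Steps most likely to fail:

1. Step 4 (proposed new method).
   - What may go wrong: borylation at the γ-terminus of the lithiated carbamate instead of the α-carbon; loss of configuration of 6 on warming before borylation; protodeboronation of the tertiary allylboronate during ketal hydrolysis; failure to reach the bridged closed transition state, so that intermolecular allylboration or an open pathway without chirality transfer takes over; acid-induced dehydration or ether formation of the tertiary alcohol.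
   - Fallback with known chemistry, from 3 back to 11: CuBr·SMe2-catalysed conjugate addition of isopropenylmagnesium bromide to 3 (TMSCl, THF, −78 °C, then dilute acid) should give 2,6-dimethylhept-6-en-3-one F1. Reagent-controlled asymmetric allylboration of this ketone with the appropriate enantiomer of B-allyl-10-phenyl-9-borabicyclo[3.3.2]decane (Et2O, −78 °C, oxidative work-up) should give (R)-7-methyl-4-(propan-2-yl)octa-1,7-dien-4-ol F2. The reagent has to tell isopropyl from the unbranched chain, so the enantiomeric purity may need upgrading on a chiral phase. Ring-closing metathesis of F2 with the second-generation Grubbs catalyst (CH2Cl2, 40 °C) then forms the C1=C2 double bond and delivers 11. This replaces the chirality relay by reagent control and the two-bond event by two separate C–C bond formations.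

2. Step 6.
   - What may go wrong: incomplete second coupling next to the bulky silyl ether; reductive elimination at the substituted allyl terminus giving 1,1-dimethylallyl groups; thermal loss of the silyl group from the electron-poor aryl ether.
   - Fallback, from 13 back to 15: twofold Stille coupling of 13 with allyltributylstannane (Pd(PPh3)4, DMF, 80 °C) has no regiochemical issue and should give 4-[(tert-butyldimethylsilyl)oxy]-3,5-di(prop-2-en-1-yl)benzaldehyde F3. Twofold cross-metathesis with excess 2-methylbut-2-ene (second-generation Grubbs catalyst, CH2Cl2, 40 °C) then converts both allyl groups into prenyl groups and gives 15.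

3. Step 8.
   - What may go wrong: acylation of the hindered alkoxide too slow, leaving time for attack of the alkoxide on the aryl silyl ether or for decomposition of the acid chloride.
   - Fallback, from 16 and 11 back to 19: instead of an anionic alkoxide, the neutral alcohol is acylated under nucleophilic catalysis (Shiina esterification). Acid 16 with 2-methyl-6-nitrobenzoic anhydride and Et3N in toluene should give 4-[(tert-butyldimethylsilyl)oxy]-3,5-bis(3-methylbut-2-en-1-yl)benzoic 2-methyl-6-nitrobenzoic anhydride F4. DMAP then relays the less hindered, more electron-rich acyl group to 11 (rt to 60 °C) to give 19.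

**Further compounds**

F1 | step 4 | 2,6-dimethylhept-6-en-3-one | CC(C)C(=O)CCC(C)=C
F2 | step 4 | (R)-7-methyl-4-(propan-2-yl)octa-1,7-dien-4-ol | O[C@@](CCC(C)=C)(C(C)C)CC=C
F3 | step 6 | 4-[(tert-butyldimethylsilyl)oxy]-3,5-di(prop-2-en-1-yl)benzaldehyde | O=Cc1cc(CC=C)c(O[Si](C)(C)C(C)(C)C)c(CC=C)c1
F4 | step 8 | 4-[(tert-butyldimethylsilyl)oxy]-3,5-bis(3-methylbut-2-en-1-yl)benzoic 2-methyl-6-nitrobenzoic anhydride | O=C(OC(=O)c1c(C)cccc1[N+](=O)[O-])c1cc(CC=C(C)C)c(O[Si](C)(C)C(C)(C)C)c(CC=C(C)C)c1
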